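## Retrosynthetic overview
1. The target comes from one global hydride reduction of a 2-aryl-2,3-dihydrobenzofuran carrying 3-CHO, a 5-(E)-acrylate and a 4'-O-acetyl group. The acrylate comes from a Heck reaction on a 5-bromide, and the CHO from glycol cleavage of a 3-(dioxolanyl) group.
2. The dihydrobenzofuran is the only ring built. It comes from an anodic dehydrogenative [3+2] of 4-bromoguaiacol with an (E)-styryl-dioxolane, which forms C3–C3a and C2–O in the same electrolysis.
3. Both ring stereocentres are induced by the dioxolane stereocentre of D-mannitol-derived (R)-glyceraldehyde acetonide. Its stereogenic carbon ends up as the CH2OH carbon.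
4. The styryl-dioxolane comes from a Heck reaction of 4-bromo-2,6-dimethoxyphenyl acetate with (S)-vinyl-dioxolane, which comes from Wittig methylenation of the aldehyde.

Assumption: the facial sense of step 3 follows the inside-alkoxy (1,2-anti) model for additions to allylic ethers, which makes the cheap D-mannitol-derived (R)-aldehyde the correct enantiomer to buy.

## Route

Step 1
Reactants: 1 (R)-2,2-dimethyl-1,3-dioxolane-4-carbaldehyde ((R)-glyceraldehyde acetonide)
Product: 2 (S)-4-ethenyl-2,2-dimethyl-1,3-dioxolane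
Conditions: Ph3PCH3Br (1.2 equiv), KOtBu (1.15 equiv), Et2O/THF, 0 °C; then 1, −78 °C → rt; distil
Reagents that add atoms: methyltriphenylphosphonium bromide, C[P+](c1ccccc1)(c1ccccc1)c1ccccc1.[Br-]
Why: Wittig methylenation with the non-stabilised ylide consumes the α-alkoxy aldehyde at low temperature before it can enolise, so the bought stereocentre is carried over unchanged (R becomes S only through CIP ranking).

Step 2
Reactants: 3 4-bromo-2,6-dimethoxyphenol; 2 (S)-4-ethenyl-2,2-dimethyl-1,3-dioxolane
Product: 5 4-[(E)-2-[(4S)-2,2-dimethyl-1,3-dioxolan-4-yl]ethenyl]-2,6-dimethoxyphenyl acetate, via bromoaryl acetate 4 (not isolated)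
Conditions: Ac2O (1.05 equiv), Et3N (3.5 equiv), DMAP (1 mol %), DMF, rt, 30 min; then 2 (1.5 equiv), Pd(OAc)2 (3 mol %), P(o-tol)3 (8 mol %), 95 °C, sealed tube
Reagents that add atoms: acetic anhydride, CC(=O)OC(C)=O
Why: O-acetylation followed by a Mizoroki–Heck reaction, in which aryl-Pd adds to the unsubstituted alkene terminus and β-hydride elimination of the benzylic H gives the conjugated E-styrene without touching the allylic stereocentre, while the acetate activates C–Br and masks the oxidation-prone syringyl phenol for steps 3 and 5.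

Step 3
Reactants: 5 4-[(E)-2-[(4S)-2,2-dimethyl-1,3-dioxolan-4-yl]ethenyl]-2,6-dimethoxyphenyl acetate; 6 4-bromo-2-methoxyphenol
Product: 7 4-[(2S,3S)-5-bromo-3-[(4S)-2,2-dimethyl-1,3-dioxolan-4-yl]-7-methoxy-2,3-dihydro-1-benzofuran-2-yl]-2,6-dimethoxyphenyl acetate
Conditions: undivided cell, BDD anode | Pt cathode, 6 (2.5 equiv, slow addition), nBu4NPF6 (0.1 M), 2,6-lutidine (0.5 equiv), HFIP/CH2Cl2 4:1, 5 mA cm⁻², 2.2 F per mol of 6, 0 °C → rt, N2; chromatography
Reagents that add atoms: none
Why: Proposed new method: a substrate-controlled anodic dehydrogenative [3+2] annulation in which an allylic dioxolane stereocentre fixes the absolute configuration – 6 (estimated Ep ≈ +1.2 V vs SCE, lowered by lutidine) is oxidised selectively over 5 (estimated ≈ +1.6 V because of the 4-OAc group) to the HFIP-solvated phenoxyl/phenoxenium species, whose only unsubstituted ortho/para carbon (C6) is attacked by the styrene β-carbon of 5 (regiochemistry set by formation of the benzylic radical/cation, which is oxidised further at the same potential); the alkene reacts through the staggered inside-alkoxy conformer (C–O inside, C–CH2O anti to the incoming arene, H outside), so the new C3–aryl bond forms 1,2-anti to the dioxolane C–O; the dienone oxygen then closes on the benzylic cation trans to the bulky dioxolanyl group (setting C2), loss of H+ rearomatises and H2 leaves at the cathode; the minor facial diastereomer is removed by chromatography so 7 is a single stereoisomer; the closest known reaction types are the racemic anodic and photocatalytic oxidative [3+2] cycloadditions of 4-methoxyphenols with anethole-type alkenes and the ortho-selective anodic phenol–arene cross-coupling of 4-substituted guaiacols in HFIP, neither of which has been shown for a 4-haloguaiacol/alkene pair or with acyclic 1,2-induction from an allylic stereocentre.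

Step 4
Reactants: 7 4-[(2S,3S)-5-bromo-3-[(4S)-2,2-dimethyl-1,3-dioxolan-4-yl]-7-methoxy-2,3-dihydro-1-benzofuran-2-yl]-2,6-dimethoxyphenyl acetate; 8 methyl acrylate
Product: 9 methyl (E)-3-[(2S,3S)-2-(4-acetoxy-3,5-dimethoxyphenyl)-3-[(4S)-2,2-dimethyl-1,3-dioxolan-4-yl]-7-methoxy-2,3-dihydro-1-benzofuran-5-yl]prop-2-enoate
Conditions: 8 (3 equiv), Pd(OAc)2 (5 mol %), P(o-tol)3 (15 mol %), Et3N (2.5 equiv), dry DMF, 100 °C
Reagents that add atoms: none
Why: Mizoroki–Heck coupling of the only C–Br bond with an electron-poor acrylate gives the E-cinnamate exclusively, and the anhydrous tertiary-amine medium leaves the acetate, the acetonide and both ring stereocentres untouched.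

Step 5
Reactants: 9 methyl (E)-3-[(2S,3S)-2-(4-acetoxy-3,5-dimethoxyphenyl)-3-[(4S)-2,2-dimethyl-1,3-dioxolan-4-yl]-7-methoxy-2,3-dihydro-1-benzofuran-5-yl]prop-2-enoate
Product: 11 methyl (E)-3-[(2S,3S)-2-(4-acetoxy-3,5-dimethoxyphenyl)-3-formyl-7-methoxy-2,3-dihydro-1-benzofuran-5-yl]prop-2-enoate, via diol 10 (not isolated)
Conditions: H5IO6 (1.5 equiv), EtOAc, 0 °C → rt, 2 h; filter, cold NaHCO3 wash, use crude at once
Reagents that add atoms: none
Why: Periodic acid hydrolyses the terminal acetonide and carries out the Malaprade glycol cleavage in one flask; no free phenol is present to be oxidised, the non-basic medium avoids E1cB opening of the β-aryloxy aldehyde, and any enolisation at C3 returns to the favoured trans isomer because C2 stays fixed.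

Step 6
Reactants: 11 methyl (E)-3-[(2S,3S)-2-(4-acetoxy-3,5-dimethoxyphenyl)-3-formyl-7-methoxy-2,3-dihydro-1-benzofuran-5-yl]prop-2-enoate
Product: 12 4-[(2S,3R)-3-(hydroxymethyl)-5-[(E)-3-hydroxyprop-1-enyl]-7-methoxy-2,3-dihydro-1-benzofuran-2-yl]-2,6-dimethoxyphenol (target)
Conditions: DIBAL-H (8 equiv), CH2Cl2, −78 → −20 °C; aq. Rochelle salt
Reagents that add atoms: none
Why: DIBAL-H 1,2-reduction converts the aldehyde to CH2OH at −78 °C before it can epimerise or eliminate, reduces the enoate to the E-allylic alcohol and cleaves the aryl acetate in the same operation, with no stereocentre involved (3S becomes 3R only through CIP ranking).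

## Compound list
1 | (R)-2,2-dimethyl-1,3-dioxolane-4-carbaldehyde | O=C[C@H]1COC(C)(C)O1 | starting material
2 | (S)-4-ethenyl-2,2-dimethyl-1,3-dioxolane | C=C[C@H]1COC(C)(C)O1 | intermediate
3 | 4-bromo-2,6-dimethoxyphenol | COc1cc(Br)cc(OC)c1O | starting material
4 | 4-bromo-2,6-dimethoxyphenyl acetate | COc1cc(Br)cc(OC)c1OC(C)=O | intermediate
5 | 4-[(E)-2-[(4S)-2,2-dimethyl-1,3-dioxolan-4-yl]ethenyl]-2,6-dimethoxyphenyl acetate | COc1cc(/C=C/[C@H]2COC(C)(C)O2)cc(OC)c1OC(C)=O | intermediate
6 | 4-bromo-2-methoxyphenol | COc1cc(Br)ccc1O | starting material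
7 | 4-[(2S,3S)-5-bromo-3-[(4S)-2,2-dimethyl-1,3-dioxolan-4-yl]-7-methoxy-2,3-dihydro-1-benzofuran-2-yl]-2,6-dimethoxyphenyl acetate | COc1cc([C@H]2Oc3c(OC)cc(Br)cc3[C@@H]2[C@H]4COC(C)(C)O4)cc(OC)c1OC(C)=O | intermediate
8 | methyl acrylate | C=CC(=O)OC | starting material
9 | methyl (E)-3-[(2S,3S)-2-(4-acetoxy-3,5-dimethoxyphenyl)-3-[(4S)-2,2-dimethyl-1,3-dioxolan-4-yl]-7-methoxy-2,3-dihydro-1-benzofuran-5-yl]prop-2-enoate | COc1cc([C@H]2Oc3c(OC)cc(/C=C/C(=O)OC)cc3[C@@H]2[C@H]4COC(C)(C)O4)cc(OC)c1OC(C)=O | intermediate
10 | methyl (E)-3-[(2S,3R)-2-(4-acetoxy-3,5-dimethoxyphenyl)-3-[(1S)-1,2-dihydroxyethyl]-7-methoxy-2,3-dihydro-1-benzofuran-5-yl]prop-2-enoate | COc1cc([C@H]2Oc3c(OC)cc(/C=C/C(=O)OC)cc3[C@@H]2[C@H](O)CO)cc(OC)c1OC(C)=O | intermediate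
11 | methyl (E)-3-[(2S,3S)-2-(4-acetoxy-3,5-dimethoxyphenyl)-3-formyl-7-methoxy-2,3-dihydro-1-benzofuran-5-yl]prop-2-enoate | COc1cc([C@H]2Oc3c(OC)cc(/C=C/C(=O)OC)cc3[C@@H]2C=O)cc(OC)c1OC(C)=O | intermediate
12 | 4-[(2S,3R)-3-(hydroxymethyl)-5-[(E)-3-hydroxyprop-1-enyl]-7-methoxy-2,3-dihydro-1-benzofuran-2-yl]-2,6-dimethoxyphenol | COc1cc([C@H]2Oc3c(OC)cc(/C=C/CO)cc3[C@@H]2CO)cc(OC)c1O | target

## Step count and risks
Total steps: 6. Longest linear sequence: 6 (1 → 2 → 5 → 7 → 9 → 11 → 12).

**Step 3 (the proposed new step).**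
- Risks: ortho–ortho homocoupling of 6, sluggish capture by the electron-poor styrene, only moderate facial selectivity (estimated 4–6:1), and partial loss of the acetonide in HFIP.
- Fallback: this uses known two-electron palladium chemistry, sets out from 5 and 6, and comes back at 7.
- Phenol 6 is iodinated ortho to the hydroxyl group (NIS, MeCN, 0 °C) to give 4-bromo-2-iodo-6-methoxyphenol F1.
- F1 is then joined to 5 by the established Pd-catalysed Heck-type oxyarylation of β-substituted styrenes with o-iodophenols (Pd(OAc)2, Ag2CO3, acetone, 60 °C).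
- Oxidative addition is selective for C–I. Carbopalladation places the aryl group on the carbon next to the dioxolane, and C–O closure at the benzylic carbon gives the trans-dihydrobenzofuran.
- The dioxolane again differentiates the two faces, and the diastereomers are separated by chromatography.

**Step 5.**
- Risk: aldehyde 11 is an α-aryl-β-aryloxy aldehyde and can ring-open by elimination or degrade on handling.
- Fallback: this sets out from 9 and comes back at 12.
- The acetonide is hydrolysed separately (80 % aq. AcOH, 40 °C) and diol 10 is isolated.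
- Diol 10 is cleaved with silica-supported NaIO4 in CH2Cl2 at 0 °C, and the filtrate is run straight into NaBH4/MeOH at −20 °C. The aldehyde is therefore reduced within minutes and is never concentrated.
- This gives methyl (E)-3-[(2S,3R)-2-(4-acetoxy-3,5-dimethoxyphenyl)-3-(hydroxymethyl)-7-methoxy-2,3-dihydro-1-benzofuran-5-yl]prop-2-enoate F2.
- The remaining enoate and acetate of F2 are then reduced with DIBAL-H to give 12.

**Step 2.**
- Risks: loss of volatile 2, and β-hydride elimination or Pd–H chain walking toward the dioxolane C–H, which gives an enol ether.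
- Fallback: this sets out from 2 and comes back at 5.
- Commercial 4-vinylsyringol (2,6-dimethoxy-4-vinylphenol) is acetylated (Ac2O, pyridine) to give 4-ethenyl-2,6-dimethoxyphenyl acetate F3.
- F3 is joined to 2 by E-selective olefin cross-metathesis (Hoveyda–Grubbs II, CH2Cl2, 40 °C, excess 2). No Pd–H species is formed, so the allylic stereocentre is not at risk.

## Further compounds
F1 | step 3 | 4-bromo-2-iodo-6-methoxyphenol | COc1cc(Br)cc(I)c1O
F2 | step 5 | methyl (E)-3-[(2S,3R)-2-(4-acetoxy-3,5-dimethoxyphenyl)-3-(hydroxymethyl)-7-methoxy-2,3-dihydro-1-benzofuran-5-yl]prop-2-enoate | COc1cc([C@H]2Oc3c(OC)cc(/C=C/C(=O)OC)cc3[C@@H]2CO)cc(OC)c1OC(C)=O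
F3 | step 2 | 4-ethenyl-2,6-dimethoxyphenyl acetate | C=Cc1cc(OC)c(OC(C)=O)c(OC)c1
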